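You read each of these flasks at 40 min, and that time means nothing until you set it against a second clock: how long the anion lasts.

all flasks: acidic substrate 0.10 M
- north-east: free base 0.095 M; electrophile 0.20 M; temperature 25 °C; run made earlier
- north-west: free base 0.095 M; electrophile 0.10 M; temperature 25 °C; run made earlier
- oak: free base 0.0950 M; electrophile 0.200 M (in portions, 5, over 25 min); temperature 25 °C; first portion at the start, last at 25 min; time 40 min
- cedar: free base 0.0950 M (fed, over 25 min); electrophile 0.200 M; the addition at 5 °C, then warmed to 25 °C; the feed brings no volume worth counting; time 40 min
- alder: free base 0.0950 M (fed, over 25 min); electrophile 0.200 M; temperature 25 °C; all else is in the flask from the start; the feed brings no volume worth counting; time 40 min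
- elm: free base 0.0950 M (fed, over 2.5 min); electrophile 0.200 M; temperature 25 °C; all else is in the flask from the start; the feed brings no volume worth counting; time 40 min
- ash: free base 0.0950 M; electrophile 0.200 M (fed, over 25 min); temperature 25 °C; all else is in the flask from the start; the feed brings no volume worth counting; time 40 min

| north-east: time / min | north-east: product / % | north-west: time / min | north-west: product / % |
|---|---|---|---|
| 2.00 | 2.9 | 0.667 | 0.5 |
| 3.00 | 4.4 | 1.33 | 0.6 |
| 5.00 | 8.1 | 2.00 | 1.2 |
| 8.00 | 11.1 | 2.50 | 1.5 |
| 15.0 | 19.9 | 3.00 | 2.1 |
| 25.0 | 29.3 | 4.00 | 3.8 |

(each reading ± 0.5 percentage points)

- amounts and yields of product count crystals too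
- given per volume of solution although it is solid: crystals
- steps thought possible: acidic substrate + free base <-> protonated base + anion; electrophile + anion <-> product; crystals <-> product
- the earlier runs do not show what temperature does; that part of a forecast is a guess

- the flask that comes out highest in amount of product, in percent of the acidic substrate charged, or "all alike" when all lie within 1.5 percentage points (oak / cedar / alder / elm / ash / all alike)
- product at the end, in percent of the acidic substrate charged, oak
- product at the end, in percent of the acidic substrate charged, cedar
- product at the end, in percent of the acidic substrate charged, alder
- product at the end, in percent of the acidic substrate charged, elm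
- product at the end, in percent of the acidic substrate charged, ash

The earlier runs set the second clock. At 3.00 min the north-east run, with twice the electrophile, holds about twice the product of the north-west run, so I read the rate as first order in c(electrophile). While c(electrophile) stays near its charge, the anion falls pseudo-first-order. I take the free base charge as the ceiling, 95.0% of the acidic substrate, and the last north-east reading, 29.3% at 25.0 min, then gives a reading of the anion's life, the time to fall by a factor e: 67.8 min.

The first clock needs one correction, because an addition spread evenly over a time arrives on average half that time late. So I use the mean dwell, the reading time minus half the addition time. Alder, ash and oak share 27.5 min, since the portions of oak are evenly spaced over the same span, while elm has 38.8 min. Product is then the ceiling times the fraction of anion gone after dwell over life. My reckoning gives 31.7% for alder and 41.4% for elm. The readings say nothing about the cold, so I reckon nothing for cedar.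

The forecast names elm, with 40% there, 31.2% for alder, 31.3% for ash, 31.2% for oak and, by a guess, 22.5% for cedar. Its ground for elm is that “Elm loses only about 1.25 min”. Its elm lies 1.4 percentage points below my reckoning.

Elm comes out highest at 39.7%, against 31.5% for alder, 30.9% for ash, 30.8% for oak and 22.8% for cedar.

    acidic substrate + free base ⇌ protonated base + anion, settled at all times (K = 43.0, ΔH = −29.0 kJ/mol)
    electrophile + anion ⇌ product (K = 7.00 /M, k = 0.00160 /M/s, Ea = 51.0 kJ/mol, ΔH = −77.0 kJ/mol)
    crystals ⇌ product, rate k3*(cs3 - [product]) while solid is left; crystals form when [product] > cs3 (solubility = 4.30 mM, k = 0.0190 /s)
    (constants at 25 °C)

In elm the anion's half-life by the forward rate of the electrophile step alone at the reading is 45 min, longer than elm's dwell of 38.8 min, and alder's dwell of 27.5 min is shorter still. A later reading takes elm's lead over cedar away: left ten times as long, elm holds 86.6% and cedar 86.3%, closer than the margin of 1.5 points.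

The runs were computed with constants of no real substance, and the scatter is random.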